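**Plan**

- The target is two resorcinol rings joined by a (Z)-hexadec-8-ene chain. Ring B carries an acetate on the C3 oxygen and a free hydroxyl on C5, two positions that are otherwise equivalent; ring A has both hydroxyls free.
- The retrosynthesis cuts ring B itself at C2–C3, C4–C5 and C5–C6. A 3-alkylcyclobutenone (C1, C2, C5, C6) and (triisopropylsiloxy)acetylene (C3, C4) rebuild the ring with the C5 hydroxyl free and the C3 oxygen silylated, so the acetate goes on without a statistical step.
- Further cuts: the cyclobutenone–chain bond (chain Grignard reagent plus 3-ethoxycyclobutenone), the ring A–chain bond (aryl Grignard reagent plus primary bromide, copper catalysis), and C8=C9 (Wittig reaction of two eight-carbon halides).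
- Forward order: C8 + C8 Wittig to a bromo chloride; ring A attached at the bromide; the four-membered ring attached at the chloride; ring B grown from the four-membered ring; acetylation; removal of the three silyl ethers.
- Stereochemistry: the only element is the C8=C9 Z double bond. It comes from the kinetic cis selectivity of a non-stabilised ylide under lithium-free conditions, and no later step should isomerise it.

Key step: step 9

Remark on the chemistry: lithium ethynolate is assumed to be silylated on oxygen by a bulky silyl triflate, as its 2-alkyl homologues are, and the resulting parent siloxyalkyne is assumed to survive heating to 110 °C.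

**Route**

Step 1
Reactants: 1 5-bromoresorcinol
Product: 2 1-bromo-3,5-bis(tert-butyldimethylsilyloxy)benzene
Conditions: TBSCl, imidazole, DMF, 20 °C
Reagents that add atoms: tert-butyldimethylsilyl chloride CC(C)(C)[Si](C)(C)Cl
Why: Imidazole-promoted silylation of both phenols is routine, and the aryl silyl ethers should be inert to the magnesium and copper chemistry ahead and removable with fluoride at the end.

Step 2
Reactants: 3 8-bromooctan-1-ol
Product: 4 8-bromooctanal
Conditions: TEMPO (cat.), PhI(OAc)2, CH2Cl2, 20 °C
Reagents that add atoms: none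
Why: TEMPO-catalysed oxidation of a primary alcohol (oxoammonium mechanism) stops at the aldehyde and leaves the primary bromide alone.

Step 3
Reactants: 5 1-bromo-8-chlorooctane
Product: 6 (8-chlorooctyl)triphenylphosphonium bromide
Conditions: PPh3 (1 equiv), MeCN, 82 °C
Reagents that add atoms: triphenylphosphine c1ccc(cc1)P(c1ccccc1)c1ccccc1
Why: Quaternisation of the phosphine by SN2 displacement should occur at the C–Br end, because bromide leaves far faster than chloride.

Step 4
Reactants: 6 (8-chlorooctyl)triphenylphosphonium bromide; 4 8-bromooctanal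
Product: 8 (Z)-1-bromo-16-chlorohexadec-8-ene, via ylide 7 (not isolated)
Conditions: NaN(SiMe3)2, THF, −20 °C; then 4, −78 → 20 °C
Reagents that add atoms: none
Why: Wittig olefination of a non-stabilised ylide under lithium-free conditions at low temperature is kinetically cis-selective and sets the C8=C9 Z double bond, carbonyl addition outruns alkylation of the ylide by either primary halide, and any E isomer can be removed on AgNO3-impregnated silica.

Step 5
Reactants: 2 1-bromo-3,5-bis(tert-butyldimethylsilyloxy)benzene; 8 (Z)-1-bromo-16-chlorohexadec-8-ene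
Product: 10 1-[(Z)-16-chlorohexadec-8-enyl]-3,5-bis(tert-butyldimethylsilyloxy)benzene, via aryl Grignard 9 (not isolated)
Conditions: 2, Mg turnings, THF, 50 °C; then 8, Li2CuCl4 (cat.), THF/NMP, 0 → 20 °C
Reagents that add atoms: none
Why: Kochi-type copper-catalysed coupling of an aryl Grignard reagent with a primary alkyl bromide forms the aryl–CH2 bond of ring A, while the primary chloride does not react at or below room temperature, so the two chain ends stay differentiated.

Step 6
Reactants: 11 ethoxyacetylene; 12 acetyl chloride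
Product: 14 3-ethoxycyclobut-2-en-1-one, via ketene 13 (not isolated)
Conditions: Et3N, Et2O, 0 → 20 °C (slow addition of 12)
Reagents that add atoms: none
Why: Ketene released from acetyl chloride by the amine adds [2+2] to the electron-rich ynol ether, with the nucleophilic CH terminus bonding to the ketene carbonyl carbon, which gives the vinylogous ester directly.

Step 7
Reactants: 15 ethyl formate; 16 dibromomethane; 17 triisopropylsilyl trifluoromethanesulfonate
Product: 21 (triisopropylsiloxy)acetylene, via dibromomethyllithium 18 (not isolated), via lithium dibromoethenolate 19 (not isolated), via lithium ethynolate 20 (not isolated)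
Conditions: 16, lithium 2,2,6,6-tetramethylpiperidide (LiTMP), THF, −78 °C; then 15; then LiN(SiMe3)2; then n-BuLi, −78 → 0 °C; then 17, DMPU, −78 → 0 °C
Reagents that add atoms: none
Why: This is a Kowalski ester-to-ynolate homologation in which formylation of 18 and enolisation give 19, bromine–lithium exchange and a Fritsch–Buttenberg–Wiechell-type 1,2-hydride shift (the shift that completes a Corey–Fuchs alkynylation) give ynolate 20, and the bulky silyl triflate with DMPU should trap it on oxygen.

Step 8
Reactants: 10 1-[(Z)-16-chlorohexadec-8-enyl]-3,5-bis(tert-butyldimethylsilyloxy)benzene; 14 3-ethoxycyclobut-2-en-1-one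
Product: 24 3-[(Z)-16-(3,5-bis(tert-butyldimethylsilyloxy)phenyl)hexadec-8-enyl]cyclobut-2-en-1-one, via alkyl Grignard 22 (not isolated), via cyclobutenol 23 (not isolated)
Conditions: 10, Mg turnings (BrCH2CH2Br activation), THF, 65 °C; then 14, THF, −78 °C; then 1 M HCl, 0 → 20 °C
Reagents that add atoms: water O
Why: 1,2-Addition of the Grignard reagent to the vinylogous ester, followed by acid-induced loss of the tertiary hydroxyl and hydrolysis of the enol ether (a Stork–Danheiser-type transposition), should deliver the 3-alkylcyclobutenone, and the aryl silyl ethers and the Z-olefin tolerate a cold Grignard reagent and brief dilute acid.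

Step 9
Reactants: 24 3-[(Z)-16-(3,5-bis(tert-butyldimethylsilyloxy)phenyl)hexadec-8-enyl]cyclobut-2-en-1-one; 21 (triisopropylsiloxy)acetylene
Product: 29 3-[(Z)-16-(3,5-bis(tert-butyldimethylsilyloxy)phenyl)hexadec-8-enyl]-5-(triisopropylsiloxy)phenol, via vinylketene 25 (not isolated), via vinylcyclobutenone 26 (not isolated), via dienylketene 27 (not isolated), via cyclohexadienone 28 (not isolated)
Conditions: 21 (3 equiv), toluene (dilute), 80 °C then 110 °C
Reagents that add atoms: none
Why: In this Danheiser benzannulation, cyclobutenone 24 should open at 80 °C by a 4π-electron electrocyclic reaction to vinylketene 25, which adds [2+2] to the ynol ether to give 4-vinylcyclobutenone 26; a second 4π opening gives dienylketene 27, whose 6π-electron disrotatory electrocyclisation closes ring B as dienone 28, and this tautomerises to the phenol. The closest known reaction type is the thermal annulation of 3-alkylcyclobutenones with alkoxy- and trialkylsiloxyalkynes to resorcinol monoethers. Bonds C2–C3 and C4–C5 arise in the ketene–alkyne cycloaddition and C5–C6 in the electrocyclic closure, so the ketone oxygen ends as the free C5 phenol and the alkyne oxygen stays as the C3 silyl ether. No stereocentre is created (the sp3 centre of 26 is lost on ring opening) and the C8=C9 Z geometry is not touched. The step needs regioselectivity, which the polarisation of the ynol ether secures because its nucleophilic CH terminus attacks the ketene carbonyl carbon, and chemoselectivity, which an excess of the far more nucleophilic alkyne at moderate dilution secures so that neither the isolated Z-olefin nor the product phenol competes for the ketene.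

Step 10
Reactants: 29 3-[(Z)-16-(3,5-bis(tert-butyldimethylsilyloxy)phenyl)hexadec-8-enyl]-5-(triisopropylsiloxy)phenol
Product: 30 3-[(Z)-16-(3,5-bis(tert-butyldimethylsilyloxy)phenyl)hexadec-8-enyl]-5-(triisopropylsiloxy)phenyl acetate
Conditions: Ac2O, pyridine, DMAP (cat.), CH2Cl2, 0 → 20 °C
Reagents that add atoms: acetic anhydride CC(=O)OC(C)=O
Why: DMAP-catalysed acylation of the single free phenol is unambiguous because the other three phenolic oxygens are silylated.

Step 11
Reactants: 30 3-[(Z)-16-(3,5-bis(tert-butyldimethylsilyloxy)phenyl)hexadec-8-enyl]-5-(triisopropylsiloxy)phenyl acetate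
Product: 31 oncostemonol B
Conditions: HF·pyridine, excess pyridine, THF, 0 → 20 °C; pH 7 buffer quench
Reagents that add atoms: none
Why: Fluoride-driven cleavage of the three aryl silyl ethers under buffered, mildly acidic conditions should never generate a phenoxide, so the aryl acetate is neither hydrolysed nor passed between phenols, and the diluted reagent leaves the olefin alone.

**Compound list**

1 | 5-bromoresorcinol | Oc1cc(O)cc(Br)c1 | starting material
2 | 1-bromo-3,5-bis(tert-butyldimethylsilyloxy)benzene | CC(C)(C)[Si](C)(C)Oc1cc(Br)cc(O[Si](C)(C)C(C)(C)C)c1 | intermediate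
3 | 8-bromooctan-1-ol | OCCCCCCCCBr | starting material
4 | 8-bromooctanal | O=CCCCCCCCBr | intermediate
5 | 1-bromo-8-chlorooctane | ClCCCCCCCCBr | starting material
6 | (8-chlorooctyl)triphenylphosphonium bromide | ClCCCCCCCC[P+](c1ccccc1)(c1ccccc1)c1ccccc1.[Br-] | intermediate
7 | (8-chlorooctylidene)triphenylphosphorane (ylide, formed in situ) | ClCCCCCCCC=P(c1ccccc1)(c1ccccc1)c1ccccc1 | intermediate
8 | (Z)-1-bromo-16-chlorohexadec-8-ene | ClCCCCCCC/C=C\CCCCCCCBr | intermediate
9 | 3,5-bis(tert-butyldimethylsilyloxy)phenylmagnesium bromide (formed in situ) | CC(C)(C)[Si](C)(C)Oc1cc([Mg]Br)cc(O[Si](C)(C)C(C)(C)C)c1 | intermediate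
10 | 1-[(Z)-16-chlorohexadec-8-enyl]-3,5-bis(tert-butyldimethylsilyloxy)benzene | ClCCCCCCC/C=C\CCCCCCCc1cc(O[Si](C)(C)C(C)(C)C)cc(O[Si](C)(C)C(C)(C)C)c1 | intermediate
11 | ethoxyacetylene | C#COCC | starting material
12 | acetyl chloride | CC(=O)Cl | starting material
13 | ketene (formed in situ) | C=C=O | intermediate
14 | 3-ethoxycyclobut-2-en-1-one | CCOC1=CC(=O)C1 | intermediate
15 | ethyl formate | CCOC=O | starting material
16 | dibromomethane | BrCBr | starting material
17 | triisopropylsilyl trifluoromethanesulfonate | CC(C)[Si](OS(=O)(=O)C(F)(F)F)(C(C)C)C(C)C | starting material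
18 | dibromomethyllithium (formed in situ) | [Li]C(Br)Br | intermediate
19 | lithium 2,2-dibromoethenolate (formed in situ) | [Li]OC=C(Br)Br | intermediate
20 | lithium ethynolate (formed in situ) | [Li]OC#C | intermediate
21 | (triisopropylsiloxy)acetylene | C#CO[Si](C(C)C)(C(C)C)C(C)C | intermediate
22 | (Z)-16-[3,5-bis(tert-butyldimethylsilyloxy)phenyl]hexadec-8-enylmagnesium chloride (formed in situ) | Cl[Mg]CCCCCCC/C=C\CCCCCCCc1cc(O[Si](C)(C)C(C)(C)C)cc(O[Si](C)(C)C(C)(C)C)c1 | intermediate
23 | 1-[(Z)-16-(3,5-bis(tert-butyldimethylsilyloxy)phenyl)hexadec-8-enyl]-3-ethoxycyclobut-2-en-1-ol (racemic, formed in situ) | CCOC1=CC(O)(CCCCCCC/C=C\CCCCCCCc2cc(O[Si](C)(C)C(C)(C)C)cc(O[Si](C)(C)C(C)(C)C)c2)C1 | intermediate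
24 | 3-[(Z)-16-(3,5-bis(tert-butyldimethylsilyloxy)phenyl)hexadec-8-enyl]cyclobut-2-en-1-one | O=C1C=C(CCCCCCC/C=C\CCCCCCCc2cc(O[Si](C)(C)C(C)(C)C)cc(O[Si](C)(C)C(C)(C)C)c2)C1 | intermediate
25 | 3-[(Z)-16-(3,5-bis(tert-butyldimethylsilyloxy)phenyl)hexadec-8-enyl]buta-1,3-dien-1-one (vinylketene, formed in situ) | O=C=CC(=C)CCCCCCC/C=C\CCCCCCCc1cc(O[Si](C)(C)C(C)(C)C)cc(O[Si](C)(C)C(C)(C)C)c1 | intermediate
26 | 4-[(10Z)-18-(3,5-bis(tert-butyldimethylsilyloxy)phenyl)octadeca-1,10-dien-2-yl]-3-(triisopropylsiloxy)cyclobut-2-en-1-one (racemic, formed in situ) | O=C1C=C(O[Si](C(C)C)(C(C)C)C(C)C)C1C(=C)CCCCCCC/C=C\CCCCCCCc2cc(O[Si](C)(C)C(C)(C)C)cc(O[Si](C)(C)C(C)(C)C)c2 | intermediate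
27 | 5-[(Z)-16-(3,5-bis(tert-butyldimethylsilyloxy)phenyl)hexadec-8-enyl]-3-(triisopropylsiloxy)hexa-1,3,5-trien-1-one (C2 cis to C5 across C3=C4; formed in situ) | O=C=C/C(O[Si](C(C)C)(C(C)C)C(C)C)=C\C(=C)CCCCCCC/C=C\CCCCCCCc1cc(O[Si](C)(C)C(C)(C)C)cc(O[Si](C)(C)C(C)(C)C)c1 | intermediate
28 | 5-[(Z)-16-(3,5-bis(tert-butyldimethylsilyloxy)phenyl)hexadec-8-enyl]-3-(triisopropylsiloxy)cyclohexa-2,4-dien-1-one (formed in situ) | O=C1C=C(O[Si](C(C)C)(C(C)C)C(C)C)C=C(CCCCCCC/C=C\CCCCCCCc2cc(O[Si](C)(C)C(C)(C)C)cc(O[Si](C)(C)C(C)(C)C)c2)C1 | intermediate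
29 | 3-[(Z)-16-(3,5-bis(tert-butyldimethylsilyloxy)phenyl)hexadec-8-enyl]-5-(triisopropylsiloxy)phenol | Oc1cc(O[Si](C(C)C)(C(C)C)C(C)C)cc(CCCCCCC/C=C\CCCCCCCc2cc(O[Si](C)(C)C(C)(C)C)cc(O[Si](C)(C)C(C)(C)C)c2)c1 | intermediate
30 | 3-[(Z)-16-(3,5-bis(tert-butyldimethylsilyloxy)phenyl)hexadec-8-enyl]-5-(triisopropylsiloxy)phenyl acetate | CC(=O)Oc1cc(O[Si](C(C)C)(C(C)C)C(C)C)cc(CCCCCCC/C=C\CCCCCCCc2cc(O[Si](C)(C)C(C)(C)C)cc(O[Si](C)(C)C(C)(C)C)c2)c1 | intermediate
31 | oncostemonol B, 3-[(Z)-16-(3,5-dihydroxyphenyl)hexadec-8-enyl]-5-hydroxyphenyl acetate | CC(=O)Oc1cc(O)cc(CCCCCCC/C=C\CCCCCCCc2cc(O)cc(O)c2)c1 | target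

**Count**

Total: 11 steps. Longest linear sequence: 7 steps (steps 2, 4, 5, 8, 9, 10, 11).

**Steps most likely to fail**

Step 7. Three processes could spoil it: over-addition of the carbenoid reagent at the aldehyde-level stage, silylation of the unhindered ynolate on carbon (which would give a silylketene), and thermal 1,3-silyl shift of the product during isolation. The fallback generates the same ynolate by ring fragmentation instead of carbenoid rearrangement. It sets out from silyl triflate 17. 3-Phenylisoxazole F1 would be deprotonated at C5 with n-BuLi in THF at −78 °C to give 5-lithio-3-phenylisoxazole F2. On warming to about −50 °C this should break into benzonitrile and lithium ethynolate 20 with no aldehyde, carbenoid or excess base present. Trapping with 17 in THF/DMPU, followed by chromatography in place of distillation, comes back to the route at 21.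

Step 9. The transient vinylketene could be captured by the product phenol to give aryl esters, it could dimerise, or the siloxyalkyne could rearrange before it is consumed. The fallback gives up the ring construction and attaches a ring B that is differentiated beforehand. It sets out from chloride 10 and from 5-bromoresorcinol 1.
- Mono-alkylation of 1 with 4-methoxybenzyl chloride and K2CO3 in acetone would give 3-bromo-5-(4-methoxybenzyloxy)phenol F3.
- Silylation with TIPSCl and imidazole would give 1-bromo-3-(4-methoxybenzyloxy)-5-(triisopropylsiloxy)benzene F4.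
- Kumada coupling of the Grignard reagent 22 (made from 10 as in step 8) with F4, catalysed by Pd(dppf)Cl2 in THF at 50 °C, would give 1-[(Z)-16-(3,5-bis(tert-butyldimethylsilyloxy)phenyl)hexadec-8-enyl]-3-(4-methoxybenzyloxy)-5-(triisopropylsiloxy)benzene F5.
- Oxidative removal of the 4-methoxybenzyl group with DDQ in CH2Cl2/pH 7 buffer at 0 °C comes back to the route at 29.

Step 8. Insertion of magnesium into the primary chloride of a large, oily substrate may be sluggish or incomplete, Wurtz coupling may intervene, and the strained enone may degrade during the acid stage. The fallback changes the way the nucleophile is made. It sets out from chloride 10.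
- Finkelstein exchange (NaI, acetone, 56 °C) would give 1-[(Z)-16-iodohexadec-8-enyl]-3,5-bis(tert-butyldimethylsilyloxy)benzene F6.
- Iodine–lithium exchange with t-BuLi (2 equiv) in Et2O/pentane at −78 °C would give (Z)-16-[3,5-bis(tert-butyldimethylsilyloxy)phenyl]hexadec-8-enyllithium F7.
- Addition of F7 to 14 at −78 °C and quenching into cold, weakly acidic buffer comes back to the route at cyclobutenol 23 and, after the same transposition, at 24.

**Further compounds**

F1 | step 7 | 3-phenylisoxazole | c1ccc(cc1)-c1ccon1
F2 | step 7 | 5-lithio-3-phenylisoxazole | [Li]c1cc(-c2ccccc2)no1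
F3 | step 9 | 3-bromo-5-(4-methoxybenzyloxy)phenol | COc1ccc(COc2cc(O)cc(Br)c2)cc1
F4 | step 9 | 1-bromo-3-(4-methoxybenzyloxy)-5-(triisopropylsiloxy)benzene | COc1ccc(COc2cc(Br)cc(O[Si](C(C)C)(C(C)C)C(C)C)c2)cc1
F5 | step 9 | 1-[(Z)-16-(3,5-bis(tert-butyldimethylsilyloxy)phenyl)hexadec-8-enyl]-3-(4-methoxybenzyloxy)-5-(triisopropylsiloxy)benzene | COc1ccc(COc2cc(CCCCCCC/C=C\CCCCCCCc3cc(O[Si](C)(C)C(C)(C)C)cc(O[Si](C)(C)C(C)(C)C)c3)cc(O[Si](C(C)C)(C(C)C)C(C)C)c2)cc1
F6 | step 8 | 1-[(Z)-16-iodohexadec-8-enyl]-3,5-bis(tert-butyldimethylsilyloxy)benzene | ICCCCCCC/C=C\CCCCCCCc1cc(O[Si](C)(C)C(C)(C)C)cc(O[Si](C)(C)C(C)(C)C)c1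
F7 | step 8 | (Z)-16-[3,5-bis(tert-butyldimethylsilyloxy)phenyl]hexadec-8-enyllithium | [Li]CCCCCCC/C=C\CCCCCCCc1cc(O[Si](C)(C)C(C)(C)C)cc(O[Si](C)(C)C(C)(C)C)c1
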